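The pyrrole ring is disconnected at N1–C5. C4 and C5 of the target are bare CH positions and can therefore be the two carbons of an ethynyl group; C3, which carries the C21 chain, then becomes a tertiary propargylic carbinol, and C2, which carries the formyl carbon, a glycine α-carbon at the ester oxidation level. A monovalent silver catalyst makes the sulfonamide nitrogen add to the terminal alkyne carbon (5-endo-dig), and loss of water across C2–C3 in the same pot closes and aromatises the ring in one operation. The precursor, a β-ethynyl-β-hydroxy N-tosyl amino ester, comes from a glycinate aldol on a silyl ynone; ester-to-aldehyde adjustment and N-detosylation finish the synthesis.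

Key step: step 4

Remark on the chemistry: the glycine component is carried as its methyl ester so that methanolic desilylation cannot exchange the alkoxy group, the N-tosyl group is kept until the last step because N–H pyrrol-2-ylmethanols ionise to azafulvenes, and docosanoyl chloride is assumed to be commercially available (otherwise it is made from docosanoic acid with (COCl)2 and cat. DMF).

Step 1
Reactants: 1 docosanoyl chloride; 2 bis(trimethylsilyl)acetylene
Product: 3 1-(trimethylsilyl)tetracos-1-yn-3-one
Conditions: AlCl3 (1.1 equiv), CH2Cl2, 0 °C; ice/1 M HCl work-up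
Reagents that add atoms: none
Why: AlCl3 turns the acid chloride into an acylium species that attacks the silylalkyne at the silicon-bearing carbon, and loss of the silyl group from the β-silyl cation gives the ynone (Friedel–Crafts-type acyldesilylation), the second silyl group surviving because the ynone formed is deactivated.

Step 2
Reactants: 4 methyl N-tosylglycinate (1.5 equiv); 3 1-(trimethylsilyl)tetracos-1-yn-3-one
Product: 7 methyl 3-hydroxy-2-(tosylamino)-3-[(trimethylsilyl)ethynyl]tetracosanoate (racemic diastereomer mixture), via dilithium glycinate dianion 5 (not isolated), via tin chelate enolate 6 (not isolated)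
Conditions: LiN(i-Pr)2 (2.2 equiv per 4), THF, −78 °C; SnCl2 (1.1 equiv per 4), −78 °C; then 3 in THF, −78 → −40 °C; aq. NH4Cl
Reagents that add atoms: none
Why: Double deprotonation of 4 (N–H and α-C–H) and transmetalation to divalent tin should give a chelated, weakly basic glycinate enolate that adds 1,2 to the ketone of 3 through a closed transition state instead of enolising it, the bulky silyl group shielding the alkyne terminus from conjugate addition (chelate-enolate aldol addition); the two new stereocentres at C2 and C3 are not controlled and arise as a racemic diastereomer mixture, which is acceptable because both are erased in step 4.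

Step 3
Reactants: 7 methyl 3-hydroxy-2-(tosylamino)-3-[(trimethylsilyl)ethynyl]tetracosanoate
Product: 8 methyl 3-ethynyl-3-hydroxy-2-(tosylamino)tetracosanoate (racemic diastereomer mixture)
Conditions: K2CO3 (0.3 equiv), MeOH/THF (1:1), 0 °C
Reagents that add atoms: none
Why: Methoxide attacks silicon and the released acetylide is protonated by methanol (base-catalysed protodesilylation of an alkynylsilane), while the cold, catalytic conditions should keep retro-aldol cleavage slow and methanol cannot scramble a methyl ester.

Step 4
Reactants: 8 methyl 3-ethynyl-3-hydroxy-2-(tosylamino)tetracosanoate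
Product: 10 methyl 3-heneicosyl-1-tosyl-1H-pyrrole-2-carboxylate, via hydroxy dihydropyrrole 9 (not isolated)
Conditions: AgNO3 on SiO2 (10% w/w; 10 mol% monovalent silver), CH2Cl2, rt, dark; then pyridinium p-toluenesulfonate (10 mol%), rt
Reagents that add atoms: none
Why: Monovalent silver binds the terminal C≡C of 8 as a π-acid and the tosylamide nitrogen adds anti to the metal at the terminal carbon, so that the N1–C5 bond forms and the five-membered ring closes in the 5-endo-dig mode; protodemetalation of the vinylsilver species then gives the 3-hydroxy-2,3-dihydropyrrole 9. The tertiary hydroxyl at C3 of 9 is allylic to the N-sulfonyl enamine, so it ionises under the mild acid to a vinylogous N-sulfonyliminium ion, and loss of the ester-activated C2–H delivers the aromatic pyrrole 10. The closest known reaction type is the silver- or gold-catalysed cycloisomerisation–dehydration of N-sulfonyl 1-amino-3-alkyn-2-ols to pyrroles. No stereocentre is formed and both stereocentres of 8 are destroyed, so the diastereomer mixture should converge on one product. The step needs N-attack at the terminal and not the internal alkyne carbon: the alternative 4-exo-dig closure would give a strained azetidine, the C3 hydroxyl cannot reach the alkyne, and addition of the ester carbonyl is non-productive because a methyl ester cannot shed its alkyl group, so only the 5-endo pathway leads forward.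

Step 5
Reactants: 10 methyl 3-heneicosyl-1-tosyl-1H-pyrrole-2-carboxylate
Product: 11 (3-heneicosyl-1-tosyl-1H-pyrrol-2-yl)methanol
Conditions: i-Bu2AlH (2.5 equiv), CH2Cl2, −78 → 0 °C; aq. potassium sodium tartrate (KNaC4H4O6) work-up
Reagents that add atoms: none
Why: i-Bu2AlH should reduce the ester to the primary alcohol at low temperature without touching the sulfonamide (hydride reduction of an ester), and the retained N-tosyl group prevents ionisation of the pyrrolylcarbinol to an azafulvene, the pathway that causes over-reduction to the 2-methylpyrrole and oligomerisation in N–H pyrroles.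

Step 6
Reactants: 11 (3-heneicosyl-1-tosyl-1H-pyrrol-2-yl)methanol
Product: 12 3-heneicosyl-1-tosyl-1H-pyrrole-2-carbaldehyde
Conditions: MnO2 (activated, 15 equiv), CH2Cl2, rt
Reagents that add atoms: none
Why: Activated MnO2 selectively oxidises the pyrrolyl (benzylic-type) carbinol to the aldehyde and stops there (heterogeneous MnO2 oxidation of an activated alcohol).

Step 7
Reactants: 12 3-heneicosyl-1-tosyl-1H-pyrrole-2-carbaldehyde
Product: 13 3-heneicosyl-1H-pyrrole-2-carbaldehyde (target)
Conditions: LiOH·H2O (3 equiv), THF/H2O (4:1), 40 °C
Reagents that add atoms: none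
Why: Hydroxide attacks sulfur and expels the pyrrolide, a good leaving group because the 2-formyl group stabilises it (nucleophilic N-desulfonylation of an acyl-activated N-sulfonylpyrrole), while hydroxide instead of an alkoxide avoids an alkyl sulfonate that could N-alkylate the product and the non-enolisable aldehyde tolerates the base.

Compound list
1 | docosanoyl chloride | CCCCCCCCCCCCCCCCCCCCCC(=O)Cl | starting material
2 | bis(trimethylsilyl)acetylene | C[Si](C)(C)C#C[Si](C)(C)C | starting material
3 | 1-(trimethylsilyl)tetracos-1-yn-3-one | CCCCCCCCCCCCCCCCCCCCCC(=O)C#C[Si](C)(C)C | intermediate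
4 | methyl N-tosylglycinate | COC(=O)CNS(=O)(=O)c1ccc(C)cc1 | starting material
5 | dilithium dianion of methyl N-tosylglycinate (N-lithio lithium enolate) | [Li+].[Li+].COC([O-])=C[N-]S(=O)(=O)c1ccc(C)cc1 | intermediate
6 | divalent tin chelate enolate of methyl N-tosylglycinate (tin bridging enolate O and sulfonamide N) | COC1=CN(S(=O)(=O)c2ccc(C)cc2)[Sn]O1 | intermediate
7 | methyl 3-hydroxy-2-(tosylamino)-3-[(trimethylsilyl)ethynyl]tetracosanoate (racemic, both diastereomers, no configuration assigned) | CCCCCCCCCCCCCCCCCCCCCC(O)(C#C[Si](C)(C)C)C(NS(=O)(=O)c1ccc(C)cc1)C(=O)OC | intermediate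
8 | methyl 3-ethynyl-3-hydroxy-2-(tosylamino)tetracosanoate (racemic, both diastereomers, no configuration assigned) | CCCCCCCCCCCCCCCCCCCCCC(O)(C#C)C(NS(=O)(=O)c1ccc(C)cc1)C(=O)OC | intermediate
9 | methyl 3-heneicosyl-3-hydroxy-1-tosyl-2,3-dihydro-1H-pyrrole-2-carboxylate (racemic, both diastereomers) | CCCCCCCCCCCCCCCCCCCCCC1(O)C=CN(S(=O)(=O)c2ccc(C)cc2)C1C(=O)OC | intermediate
10 | methyl 3-heneicosyl-1-tosyl-1H-pyrrole-2-carboxylate | CCCCCCCCCCCCCCCCCCCCCc1ccn(S(=O)(=O)c2ccc(C)cc2)c1C(=O)OC | intermediate
11 | (3-heneicosyl-1-tosyl-1H-pyrrol-2-yl)methanol | CCCCCCCCCCCCCCCCCCCCCc1ccn(S(=O)(=O)c2ccc(C)cc2)c1CO | intermediate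
12 | 3-heneicosyl-1-tosyl-1H-pyrrole-2-carbaldehyde | CCCCCCCCCCCCCCCCCCCCCc1ccn(S(=O)(=O)c2ccc(C)cc2)c1C=O | intermediate
13 | 3-heneicosyl-1H-pyrrole-2-carbaldehyde (achiral) | CCCCCCCCCCCCCCCCCCCCCc1cc[nH]c1C=O | target

Total step count: 7. Longest linear sequence: 7 steps (1 → 3 → 7 → 8 → 10 → 11 → 12 → 13).

Steps most likely to fail

Step 4. Silver may be tied up as the acetylide of the terminal alkyne so that turnover stops. The tertiary propargylic alcohol may instead rearrange in the Meyer–Schuster sense, or the sequence may stall before dehydration. The fallback replaces metal catalysis by an electrophile-induced closure and sets out from 8. Treatment with I2 (3 equiv) and NaHCO3 in MeCN at 0 °C should give, by iodonium-triggered 5-endo-dig attack of the sulfonamide, methyl 3-heneicosyl-3-hydroxy-4-iodo-1-tosyl-2,3-dihydro-1H-pyrrole-2-carboxylate F1. Acid-catalysed dehydration (cat. TsOH·H2O, CH2Cl2, rt) should then give methyl 3-heneicosyl-4-iodo-1-tosyl-1H-pyrrole-2-carboxylate F2. Hydrogenolysis of the C–I bond (H2 at 1 atm, Pd/C, Et3N, EtOAc) brings the material back to the route at 10.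

Step 2. The enolate may transfer a proton from the α-methylene of the ynone instead of forming the C–C bond, may add in a conjugate sense, or the aldolate may revert on warming, all of which lower conversion. The fallback uses a nearly neutral, catalytic aldol and sets out from 3. Methyl isocyanoacetate with Ag2O (5 mol%) and PPh3 (10 mol%) in CH2Cl2 at rt should add to the ketone and close to methyl 5-heneicosyl-5-[(trimethylsilyl)ethynyl]-4,5-dihydro-1,3-oxazole-4-carboxylate F3 (isocyanoacetate aldol to an oxazoline). Methanolysis of the oxazoline (HCl in MeOH, rt, then NaHCO3 work-up) should give methyl 2-amino-3-hydroxy-3-[(trimethylsilyl)ethynyl]tetracosanoate F4. N-Selective sulfonylation (TsCl, Et3N, CH2Cl2, 0 °C) brings the material back to the route at 7.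

Step 3. Under base the β-hydroxy α-amino ester may fragment by retro-aldol cleavage, or eliminate, faster than the Si–C bond is cleaved. The fallback avoids base altogether and merges the desilylation with the ring closure; it sets out from 7. AgNO3 (20 mol%) in acetone/H2O (10:1) at rt in the dark should cleave the C–Si bond through the silver acetylide and its protonolysis. The same silver salt then effects the 5-endo-dig closure, and pyridinium p-toluenesulfonate completes the dehydration, so the fallback returns to the route at 10. No compound outside the compound list is made on this way (none F0).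

Further compounds
F1 | step 4 | methyl 3-heneicosyl-3-hydroxy-4-iodo-1-tosyl-2,3-dihydro-1H-pyrrole-2-carboxylate (racemic, both diastereomers) | CCCCCCCCCCCCCCCCCCCCCC1(O)C(I)=CN(S(=O)(=O)c2ccc(C)cc2)C1C(=O)OC
F2 | step 4 | methyl 3-heneicosyl-4-iodo-1-tosyl-1H-pyrrole-2-carboxylate | CCCCCCCCCCCCCCCCCCCCCc1c(I)cn(S(=O)(=O)c2ccc(C)cc2)c1C(=O)OC
F3 | step 2 | methyl 5-heneicosyl-5-[(trimethylsilyl)ethynyl]-4,5-dihydro-1,3-oxazole-4-carboxylate (racemic, both diastereomers) | CCCCCCCCCCCCCCCCCCCCCC1(C#C[Si](C)(C)C)OC=NC1C(=O)OC
F4 | step 2 | methyl 2-amino-3-hydroxy-3-[(trimethylsilyl)ethynyl]tetracosanoate (racemic, both diastereomers) | CCCCCCCCCCCCCCCCCCCCCC(O)(C#C[Si](C)(C)C)C(N)C(=O)OC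
F0 | step 3 | none | none
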